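**Plan**

- Numbering (eudesmane, also used for the nor-intermediates): ring A = C1–C5 and C10, ring B = C5–C10. C3 carries the angelate, C4 carries C15, C5 the OOH, C7 the acrylate C11(=C13)–C12, and C10 the methyl C14.
- Feature used: ring A with its C3 oxygen and C4–C15 is a reduced 2-methylanisole, and C14 lies on the same (β) face as the C3 oxygen. A 3β-hydroxyl can therefore hand C14 to a Birch-derived C5=C10 alkene.
- Cuts, in retrosynthetic order: C5–OO (ene reaction, H from C15); the angelate ester; C11–C12 (alkyne carbonylation) and C11–C13 (aldehyde homologation); C10–C14 and C5–C14 (cyclopropane); the arene (Birch); C7–C11 (triflate carbonylation); C7–C8 and C9–C10 (ethylene); C6 (one-carbon insertion).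
- Forward: ring A is bought as the arene of 3-methoxy-2-methylbenzoic acid and ring B is closed on it with ethylene. The cyclopropane then closes on C5=C10 and is reopened at C5–C14, which leaves the angular methyl and the C4=C5 alkene.
- Stereochemistry: C7 from asymmetric hydrogenation; C3 from CBS reduction (reagent control); C10 from C3 by hydroxyl delivery; C3 again from C10 in the Luche reduction; C5 from C10 by attack of singlet oxygen anti to C14; the Z ester from angelic acid.

Key step: step 11

Assumption: the absolute sense of the two catalyst-controlled steps (6 and 10) is taken from the usual models and the antipodal ligand or catalyst is used if a first run shows the opposite sense; compounds 14 to 21 are carried as C4 epimer mixtures because that centre is erased in step 13.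

**Route**

Step 1
Reactants: 1 3-methoxy-2-methylbenzoic acid
Product: 3 2-diazo-1-(3-methoxy-2-methylphenyl)ethan-1-one, via 3-methoxy-2-methylbenzoyl chloride 2 (not isolated)
Conditions: (COCl)2, cat. DMF, CH2Cl2, 0 °C → rt; evaporate; TMSCHN2 (2.2 equiv), THF/MeCN, 0 °C → rt
Reagents that add atoms: trimethylsilyldiazomethane, C[Si](C)(C)C=[N+]=[N-]
Why: First stage of the Arndt–Eistert homologation, in which acid chloride 2 acylates the nucleophilic carbon of trimethylsilyldiazomethane and loss of the silyl group leaves the α-diazoketone, whose diazo carbon becomes C6.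

Step 2
Reactants: 3 2-diazo-1-(3-methoxy-2-methylphenyl)ethan-1-one
Product: 5 (3-methoxy-2-methylphenyl)acetic acid, via (3-methoxy-2-methylphenyl)ketene 4 (not isolated)
Conditions: PhCO2Ag (10 mol%), Et3N, THF/H2O (10:1), rt, dark
Reagents that add atoms: water, O
Why: Silver-catalysed Wolff rearrangement shifts the aryl group to the diazo carbon with loss of N2, and water adds to ketene 4 to complete the one-carbon homologation.

Step 3
Reactants: 5 (3-methoxy-2-methylphenyl)acetic acid; 6 ethylene
Product: 8 7-methoxy-8-methyl-3,4-dihydronaphthalen-2(1H)-one, via (3-methoxy-2-methylphenyl)acetyl chloride 7 (not isolated)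
Conditions: (COCl)2, cat. DMF, CH2Cl2, rt; then AlCl3 (2 equiv), ethylene (1 atm), CH2Cl2, −10 °C → rt
Reagents that add atoms: ethylene 6, C=C
Why: Friedel–Crafts acylation of ethylene by the acylium ion (C7–C8) is followed by intramolecular Friedel–Crafts alkylation (C9–C10) at the only free position ortho to the side chain, which is para to the methoxy group, so ring B closes as the 2-tetralone.

Step 4
Reactants: 8 7-methoxy-8-methyl-3,4-dihydronaphthalen-2(1H)-one
Product: 9 7-methoxy-8-methyl-3,4-dihydronaphthalen-2-yl trifluoromethanesulfonate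
Conditions: NaH, THF, 0 °C; PhNTf2, 0 °C → rt
Reagents that add atoms: N-phenylbis(trifluoromethanesulfonimide), O=S(=O)(N(c1ccccc1)S(=O)(=O)C(F)(F)F)C(F)(F)F
Why: The benzylic C1 protons are the most acidic, so the arene-conjugated enolate forms and is O-sulfonylated by PhNTf2 (enol triflate formation).

Step 5
Reactants: 9 7-methoxy-8-methyl-3,4-dihydronaphthalen-2-yl trifluoromethanesulfonate
Product: 10 7-methoxy-8-methyl-3,4-dihydronaphthalene-2-carboxylic acid
Conditions: Pd(OAc)2 (5 mol%), PPh3, KOAc, CO (1 atm), DMF/H2O, 60 °C; aq. HCl work-up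
Reagents that add atoms: carbon monoxide, [C-]#[O+]; water, O
Why: Palladium-catalysed hydroxycarbonylation of an enol triflate, in which zerovalent palladium inserts into the C–OTf bond, CO inserts, and acetate then water cleave the acylpalladium to the conjugated acid, which adds C11.

Step 6
Reactants: 10 7-methoxy-8-methyl-3,4-dihydronaphthalene-2-carboxylic acid
Product: 11 (2R)-7-methoxy-8-methyl-1,2,3,4-tetrahydronaphthalene-2-carboxylic acid
Conditions: Ru(OAc)2[(R)-BINAP] (1 mol%), H2 (10 bar), MeOH, 25 °C
Reagents that add atoms: none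
Why: Ruthenium–BINAP asymmetric hydrogenation of a trisubstituted α,β-unsaturated carboxylic acid, in which the bound carboxylate holds the alkene on the chiral metal so that H2 adds to one face and C7 is set as R by the ligand (sense assigned by analogy with (E)-2-methylbut-2-enoic acid).

Step 7
Reactants: 11 (2R)-7-methoxy-8-methyl-1,2,3,4-tetrahydronaphthalene-2-carboxylic acid
Product: 12 [(2R)-7-methoxy-8-methyl-1,2,3,4-tetrahydronaphthalen-2-yl]methanol
Conditions: LiAlH4, THF, 0 °C → reflux
Reagents that add atoms: none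
Why: Hydride reduction of the carboxylic acid to the primary alcohol, which does not enolise the carboxylate and so leaves C7 untouched.

Step 8
Reactants: 12 [(2R)-7-methoxy-8-methyl-1,2,3,4-tetrahydronaphthalen-2-yl]methanol
Product: 13 (2R)-7-methoxy-8-methyl-2-[(triisopropylsilyloxy)methyl]-1,2,3,4-tetrahydronaphthalene
Conditions: TIPSCl, imidazole, DMF, rt
Reagents that add atoms: chlorotriisopropylsilane, CC(C)[Si](Cl)(C(C)C)C(C)C
Why: Silylation of the primary alcohol, giving an ether that tolerates dissolving metal, oxalic acid, borane and zinc reagents and keeps the C11 oxygen from acting as a second directing group in step 11.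

Step 9
Reactants: 13 (2R)-7-methoxy-8-methyl-2-[(triisopropylsilyloxy)methyl]-1,2,3,4-tetrahydronaphthalene
Product: 15 (7R)-11-(triisopropylsilyloxy)-12,13,14-trinoreudesm-5(10)-en-3-one (C4 epimers), via Birch dienol methyl ether 14 (not isolated)
Conditions: Li, NH3(l), THF, t-BuOH, −78 → −33 °C; NH4Cl; then (CO2H)2·2H2O, THF/MeOH/H2O, rt
Reagents that add atoms: water, O
Why: Birch reduction of an anisole leaves the donor-bearing carbons sp2, so C3 and the ring-fusion carbons C5 and C10 keep double bonds while C1 and C4 are protonated (C4 without control), and oxalic acid then hydrolyses the enol ether by C2 protonation without drawing the tetrasubstituted alkene into conjugation.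

Step 10
Reactants: 15 (7R)-11-(triisopropylsilyloxy)-12,13,14-trinoreudesm-5(10)-en-3-one (C4 epimers)
Product: 16 (3S,7R)-11-(triisopropylsilyloxy)-12,13,14-trinoreudesm-5(10)-en-3β-ol (C4 epimers)
Conditions: (R)-2-methyl-CBS-oxazaborolidine (20 mol%), BH3·SMe2, THF, −30 °C
Reagents that add atoms: none
Why: Corey–Bakshi–Shibata reduction, in which the oxazaborolidine–borane complex binds the carbonyl with the branched C4 flank as the large group and delivers hydride to the α face, so the 3β (3S) alcohol should form under catalyst control for both C4 epimers.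

Step 11
Reactants: 16 (3S,7R)-11-(triisopropylsilyloxy)-12,13,14-trinoreudesm-5(10)-en-3β-ol (C4 epimers); 17 diiodomethane
Product: 19 (3S,7R)-11-(triisopropylsilyloxy)-5β,14-cyclo-12,13-dinoreudesman-3β-ol (cyclopropane C5–C10–C14 on the β face; C4 epimers), via ethylzinc alkoxide 18 (not isolated)
Conditions: Et2Zn (5 equiv), CH2Cl2, 0 °C; then CH2I2 (10 equiv), 0 °C → rt
Reagents that add atoms: diiodomethane 17, ICI
Why: Et2Zn first turns the 3β-hydroxyl into the ethylzinc alkoxide 18, which binds the (iodomethyl)zinc carbenoid made from Et2Zn and CH2I2 and passes its CH2 to the tetrasubstituted C5=C10 alkene through the concerted butterfly transition state of the Simmons–Smith reaction. The closest known reaction type is the hydroxyl-directed cyclopropanation of cyclohex-3-enols, steroidal 5(10)-en-3-ols included. The three-membered ring closes in a single intermolecular [2+1] addition in which C14 bonds to C10 and C5 at once, so the addition is suprafacial and the two new quaternary centres are necessarily cis. Both C5 and C10 are set by the C3 stereocentre, because the pseudo-axial 3β-O–Zn reaches only the β face and C14 therefore lands on that face. The step needs face selectivity, which the homoallylic zinc alkoxide secures, helped by the silyl ether that keeps the C11 oxygen out of play and by the high nucleophilicity of the only alkene present. With the C3 oxygen axial the C4 methyl lies in or below the alkene plane in either epimer, so both should react.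

Step 12
Reactants: 19 (3S,7R)-11-(triisopropylsilyloxy)-5β,14-cyclo-12,13-dinoreudesman-3β-ol (C4 epimers)
Product: 20 (7R)-11-(triisopropylsilyloxy)-5β,14-cyclo-12,13-dinoreudesman-3-one (C4 epimers)
Conditions: Dess–Martin periodinane, CH2Cl2, rt
Reagents that add atoms: none
Why: Dess–Martin oxidation of the secondary alcohol under near-neutral conditions, which leave the cyclopropane and the silyl ether intact.

Step 13
Reactants: 20 (7R)-11-(triisopropylsilyloxy)-5β,14-cyclo-12,13-dinoreudesman-3-one (C4 epimers)
Product: 22 (7R,10S)-11-hydroxy-12,13-dinoreudesm-4-en-3-one, via desilylated cyclopropyl ketone 21 (not isolated)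
Conditions: conc. HCl, MeOH, 60 °C
Reagents that add atoms: none
Why: Acid-catalysed homoconjugate opening of a β,γ-cyclopropyl ketone, in which, after methanolysis of the silyl ether, the enol formed towards C4 pushes open the C5–C14 bond with protonation at C14, leaving C14 as the β methyl on C10 and giving the C4=C5 enone, so the C4 and C5 stereocentres vanish.

Step 14
Reactants: 22 (7R,10S)-11-hydroxy-12,13-dinoreudesm-4-en-3-one
Product: 23 (7R,10S)-3-oxo-12,13-dinoreudesm-4-en-11-al
Conditions: Dess–Martin periodinane, CH2Cl2, rt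
Reagents that add atoms: none
Why: Dess–Martin oxidation of the primary alcohol to the aldehyde without acid or base that could epimerise C7.

Step 15
Reactants: 23 (7R,10S)-3-oxo-12,13-dinoreudesm-4-en-11-al
Product: 24 (7R,10S)-12-noreudesm-4-en-11(13)-yn-3-one
Conditions: dimethyl (1-diazo-2-oxopropyl)phosphonate, K2CO3, MeOH, 0 °C → rt
Reagents that add atoms: dimethyl (1-diazo-2-oxopropyl)phosphonate, CC(=O)C(=[N+]=[N-])P(=O)(OC)OC
Why: Ohira–Bestmann variant of the Seyferth–Gilbert homologation, in which the diazomethylphosphonate anion released by methanolysis adds to the aldehyde and loss of phosphate and N2 with 1,2-hydrogen shift gives the terminal alkyne (C13), any equilibration at C7 favouring the required equatorial isomer.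

Step 16
Reactants: 24 (7R,10S)-12-noreudesm-4-en-11(13)-yn-3-one
Product: 25 methyl (7R,10S)-3-oxoeudesma-4,11(13)-dien-12-oate
Conditions: Pd(OAc)2 (1 mol%), 2-PyPPh2, MsOH, CO (30 bar), MeOH, 50 °C
Reagents that add atoms: carbon monoxide, [C-]#[O+]; methanol, CO
Why: Palladium-catalysed Markovnikov hydromethoxycarbonylation of a terminal alkyne with the 2-pyridylphosphine/sulfonic acid system, which places CO2Me (C12) on the internal carbon C11 and so gives the 2-substituted acrylate.

Step 17
Reactants: 25 methyl (7R,10S)-3-oxoeudesma-4,11(13)-dien-12-oate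
Product: 26 methyl (3S,7R,10S)-3β-hydroxyeudesma-4,11(13)-dien-12-oate
Conditions: NaBH4, CeCl3·7H2O, MeOH, −40 °C
Reagents that add atoms: none
Why: Luche reduction, in which cerium-activated 1,2-reduction of the enone by axial hydride attack on the α face, away from the C10 methyl, gives the equatorial 3β (3S) alcohol while the acrylate ester is left alone at low temperature.

Step 18
Reactants: 26 methyl (3S,7R,10S)-3β-hydroxyeudesma-4,11(13)-dien-12-oate; 27 angelic acid
Product: 29 methyl (3S,7R,10S)-3β-angeloyloxyeudesma-4,11(13)-dien-12-oate, via angelic 2,4,6-trichlorobenzoic anhydride 28 (not isolated)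
Conditions: 2,4,6-trichlorobenzoyl chloride, Et3N, toluene, rt; then 26, 75 °C
Reagents that add atoms: angelic acid 27, C/C=C(/C)C(=O)O
Why: Yamaguchi esterification, in which mixed anhydride 28 acylates the hindered allylic alcohol at the angeloyl carbonyl on heating without a nucleophilic amine catalyst, conditions under which the Z double bond of angelates does not isomerise.

Step 19
Reactants: 29 methyl (3S,7R,10S)-3β-angeloyloxyeudesma-4,11(13)-dien-12-oate
Product: 30 methyl (3S,5S,7R,10S)-3β-angeloyloxy-5α-hydroperoxyeudesma-4(15),11(13)-dien-12-oate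
Conditions: O2, tetraphenylporphyrin (cat.), hν (white LED), CH2Cl2, −20 °C
Reagents that add atoms: dioxygen, O=O
Why: Schenck ene reaction, in which singlet oxygen attacks the electron-rich tetrasubstituted C4=C5 alkene on the α face opposite the C10 methyl, bonds to C5 and takes a hydrogen from C15 (the group geminal to the acyloxy-bearing C3), giving the 5α-hydroperoxide (5S) and the C4=C15 alkene, the electron-poor angelate and acrylate alkenes being far less reactive.

**Compound list**

1 | 3-methoxy-2-methylbenzoic acid | COc1cccc(C(=O)O)c1C | starting material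
2 | 3-methoxy-2-methylbenzoyl chloride (not isolated) | COc1cccc(C(=O)Cl)c1C | intermediate
3 | 2-diazo-1-(3-methoxy-2-methylphenyl)ethan-1-one | COc1cccc(C(=O)C=[N+]=[N-])c1C | intermediate
4 | (3-methoxy-2-methylphenyl)ketene (not isolated) | COc1cccc(C=C=O)c1C | intermediate
5 | (3-methoxy-2-methylphenyl)acetic acid | COc1cccc(CC(=O)O)c1C | intermediate
6 | ethylene | C=C | starting material
7 | (3-methoxy-2-methylphenyl)acetyl chloride (not isolated) | COc1cccc(CC(=O)Cl)c1C | intermediate
8 | 7-methoxy-8-methyl-3,4-dihydronaphthalen-2(1H)-one | COc1ccc2c(c1C)CC(=O)CC2 | intermediate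
9 | 7-methoxy-8-methyl-3,4-dihydronaphthalen-2-yl trifluoromethanesulfonate | COc1ccc2c(c1C)C=C(OS(=O)(=O)C(F)(F)F)CC2 | intermediate
10 | 7-methoxy-8-methyl-3,4-dihydronaphthalene-2-carboxylic acid | COc1ccc2c(c1C)C=C(C(=O)O)CC2 | intermediate
11 | (2R)-7-methoxy-8-methyl-1,2,3,4-tetrahydronaphthalene-2-carboxylic acid | OC(=O)[C@@H]1CCc2ccc(OC)c(C)c2C1 | intermediate
12 | [(2R)-7-methoxy-8-methyl-1,2,3,4-tetrahydronaphthalen-2-yl]methanol | OC[C@@H]1CCc2ccc(OC)c(C)c2C1 | intermediate
13 | (2R)-7-methoxy-8-methyl-2-[(triisopropylsilyloxy)methyl]-1,2,3,4-tetrahydronaphthalene | CC(C)[Si](C(C)C)(C(C)C)OC[C@@H]1CCc2ccc(OC)c(C)c2C1 | intermediate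
14 | (7R)-3-methoxy-11-(triisopropylsilyloxy)-12,13,14-trinoreudesma-2,5(10)-diene, C4 epimers (not isolated) | CC(C)[Si](C(C)C)(C(C)C)OC[C@@H]1CCC2=C(C1)C(C)C(OC)=CC2 | intermediate
15 | (7R)-11-(triisopropylsilyloxy)-12,13,14-trinoreudesm-5(10)-en-3-one, C4 epimers | CC(C)[Si](C(C)C)(C(C)C)OC[C@@H]1CCC2=C(C1)C(C)C(=O)CC2 | intermediate
16 | (3S,7R)-11-(triisopropylsilyloxy)-12,13,14-trinoreudesm-5(10)-en-3β-ol, C4 epimers | CC(C)[Si](C(C)C)(C(C)C)OC[C@@H]1CCC2=C(C1)C(C)[C@@H](O)CC2 | intermediate
17 | diiodomethane | ICI | starting material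
18 | ethylzinc alkoxide of 16 (not isolated) | CC(C)[Si](C(C)C)(C(C)C)OC[C@@H]1CCC2=C(C1)C(C)[C@@H](O[Zn]CC)CC2 | intermediate
19 | (3S,7R)-11-(triisopropylsilyloxy)-5β,14-cyclo-12,13-dinoreudesman-3β-ol, β-face cyclopropane C5–C10–C14, C4 epimers | CC(C)[Si](C(C)C)(C(C)C)OC[C@@H]1CC[C@]23C[C@@]2(C1)C(C)[C@@H](O)CC3 | intermediate
20 | (7R)-11-(triisopropylsilyloxy)-5β,14-cyclo-12,13-dinoreudesman-3-one, C4 epimers | CC(C)[Si](C(C)C)(C(C)C)OC[C@@H]1CC[C@]23C[C@@]2(C1)C(C)C(=O)CC3 | intermediate
21 | (7R)-11-hydroxy-5β,14-cyclo-12,13-dinoreudesman-3-one, C4 epimers (not isolated) | OC[C@@H]1CC[C@]23C[C@@]2(C1)C(C)C(=O)CC3 | intermediate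
22 | (7R,10S)-11-hydroxy-12,13-dinoreudesm-4-en-3-one | OC[C@@H]1CC[C@@]2(C)CCC(=O)C(C)=C2C1 | intermediate
23 | (7R,10S)-3-oxo-12,13-dinoreudesm-4-en-11-al | O=C[C@@H]1CC[C@@]2(C)CCC(=O)C(C)=C2C1 | intermediate
24 | (7R,10S)-12-noreudesm-4-en-11(13)-yn-3-one | C#C[C@@H]1CC[C@@]2(C)CCC(=O)C(C)=C2C1 | intermediate
25 | methyl (7R,10S)-3-oxoeudesma-4,11(13)-dien-12-oate | C=C(C(=O)OC)[C@@H]1CC[C@@]2(C)CCC(=O)C(C)=C2C1 | intermediate
26 | methyl (3S,7R,10S)-3β-hydroxyeudesma-4,11(13)-dien-12-oate | C=C(C(=O)OC)[C@@H]1CC[C@@]2(C)CC[C@H](O)C(C)=C2C1 | intermediate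
27 | angelic acid, (Z)-2-methylbut-2-enoic acid | C/C=C(/C)C(=O)O | starting material
28 | angelic 2,4,6-trichlorobenzoic anhydride (not isolated) | C/C=C(/C)C(=O)OC(=O)c1c(Cl)cc(Cl)cc1Cl | intermediate
29 | methyl (3S,7R,10S)-3β-angeloyloxyeudesma-4,11(13)-dien-12-oate | C=C(C(=O)OC)[C@@H]1CC[C@@]2(C)CC[C@H](OC(=O)/C(C)=C\C)C(C)=C2C1 | intermediate
30 | methyl (3S,5S,7R,10S)-3β-angeloyloxy-5α-hydroperoxyeudesma-4(15),11(13)-dien-12-oate | C=C(C(=O)OC)[C@@H]1CC[C@@]2(C)CC[C@H](OC(=O)/C(C)=C\C)C(=C)[C@]2(OO)C1 | target

**Count and risks**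

Total steps: 19. Longest linear sequence: 19 steps (1 → 30); ethylene, diiodomethane and angelic acid are bought.

Steps most likely to fail:

1. Step 19 (photo-oxygenation). Hydrogen abstraction from C6 or C3 may compete with abstraction from C15. The angelate may also be oxygenated or isomerised from Z to E during long irradiation, which would give hydroperoxide mixtures that are hard to separate. The fallback oxygenates before acylation and protects the hydroperoxide. It sets out from allylic alcohol 26 and returns to the route at 30.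
   - TESCl and imidazole should give methyl 3β-(triethylsilyloxy)eudesma-4,11(13)-dien-12-oate F1.
   - Singlet oxygen (O2, tetraphenylporphyrin, hν) should give the 5α-hydroperoxide F2, with no angelate present and a bulky silyloxy group at C3 to reinforce abstraction from C15.
   - 2-Methoxypropene and PPTS mask the hydroperoxide as the 2-methoxyprop-2-yl peroxide F3.
   - TBAF buffered with AcOH frees the 3β-alcohol F4.
   - Yamaguchi angeloylation through 28 gives the angelate peroxyketal F5.
   - AcOH/THF/H2O releases the hydroperoxide.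

2. Step 10 (CBS reduction). Catalyst control at C3 may be eroded by the neighbouring C4 methyl in one of the two C4 epimers. The 3α-alcohol formed would then be carried through step 11 into the 10α-methyl series. The fallback replaces asymmetric reduction by enzymatic sorting. It sets out from ketone 15 and returns at 16.
   - NaBH4 gives 16 together with its 3α-epimer, the (3R)-alcohol F6.
   - Candida antarctica lipase B with vinyl acetate is expected, by the empirical large/medium rule for secondary alcohols (C4 large, C2 medium), to acetylate the (3R)-alcohol to the 3α-acetate F7 and leave 16, which is separated by chromatography.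
   - F7 is recycled by K2CO3/MeOH and Dess–Martin oxidation back to 15.

3. Step 6 (asymmetric hydrogenation). Enantioselectivity may be insufficient for this cyclic trisubstituted acid with its peri methyl group, and every later diastereoselective step would inherit the error. The fallback is a resolution through a covalent auxiliary. It sets out from acid 10 and returns at alcohol 12, bypassing 11.
   - H2 over Pd/C gives racemic 7-methoxy-8-methyl-1,2,3,4-tetrahydronaphthalene-2-carboxylic acid F8.
   - PivCl and Et3N give the mixed pivalic anhydride F9.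
   - (S)-4-Benzyloxazolidin-2-one with LiCl converts F9 into the (2R)-acyl oxazolidinone F10 and its (2S)-acyl diastereomer F11, which are separated by chromatography or crystallisation.
   - LiBH4 reduction of F10 gives 12 and releases the auxiliary.

**Further compounds**

F1 | step 19 | methyl (3S,7R,10S)-3β-(triethylsilyloxy)eudesma-4,11(13)-dien-12-oate | C=C(C(=O)OC)[C@@H]1CC[C@@]2(C)CC[C@H](O[Si](CC)(CC)CC)C(C)=C2C1
F2 | step 19 | methyl (3S,5S,7R,10S)-5α-hydroperoxy-3β-(triethylsilyloxy)eudesma-4(15),11(13)-dien-12-oate | C=C(C(=O)OC)[C@@H]1CC[C@@]2(C)CC[C@H](O[Si](CC)(CC)CC)C(=C)[C@]2(OO)C1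
F3 | step 19 | methyl 5α-(2-methoxyprop-2-ylperoxy)-3β-(triethylsilyloxy)eudesma-4(15),11(13)-dien-12-oate | C=C(C(=O)OC)[C@@H]1CC[C@@]2(C)CC[C@H](O[Si](CC)(CC)CC)C(=C)[C@]2(OOC(C)(C)OC)C1
F4 | step 19 | methyl 3β-hydroxy-5α-(2-methoxyprop-2-ylperoxy)eudesma-4(15),11(13)-dien-12-oate | C=C(C(=O)OC)[C@@H]1CC[C@@]2(C)CC[C@H](O)C(=C)[C@]2(OOC(C)(C)OC)C1
F5 | step 19 | methyl 3β-angeloyloxy-5α-(2-methoxyprop-2-ylperoxy)eudesma-4(15),11(13)-dien-12-oate | C=C(C(=O)OC)[C@@H]1CC[C@@]2(C)CC[C@H](OC(=O)/C(C)=C\C)C(=C)[C@]2(OOC(C)(C)OC)C1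
F6 | step 10 | (3R,7R)-11-(triisopropylsilyloxy)-12,13,14-trinoreudesm-5(10)-en-3α-ol, C4 epimers | CC(C)[Si](C(C)C)(C(C)C)OC[C@@H]1CCC2=C(C1)C(C)[C@H](O)CC2
F7 | step 10 | (3R,7R)-11-(triisopropylsilyloxy)-12,13,14-trinoreudesm-5(10)-en-3α-yl acetate, C4 epimers | CC(C)[Si](C(C)C)(C(C)C)OC[C@@H]1CCC2=C(C1)C(C)[C@H](OC(C)=O)CC2
F8 | step 6 | racemic 7-methoxy-8-methyl-1,2,3,4-tetrahydronaphthalene-2-carboxylic acid | COc1ccc2c(c1C)CC(C(=O)O)CC2
F9 | step 6 | racemic 7-methoxy-8-methyl-1,2,3,4-tetrahydronaphthalene-2-carboxylic pivalic anhydride | CC(C)(C)C(=O)OC(=O)C1CCc2ccc(OC)c(C)c2C1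
F10 | step 6 | (4S)-4-benzyl-3-[(2R)-7-methoxy-8-methyl-1,2,3,4-tetrahydronaphthalene-2-carbonyl]oxazolidin-2-one | O=C1OC[C@H](Cc2ccccc2)N1C(=O)[C@@H]1CCc2ccc(OC)c(C)c2C1
F11 | step 6 | (4S)-4-benzyl-3-[(2S)-7-methoxy-8-methyl-1,2,3,4-tetrahydronaphthalene-2-carbonyl]oxazolidin-2-one | O=C1OC[C@H](Cc2ccccc2)N1C(=O)[C@H]1CCc2ccc(OC)c(C)c2C1
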